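The six-membered ring is numbered C1–C6: C2 carries the cyclopentylmethyl arm, C4 is the quaternary carbon, C6 carries the acyl group, and C1, C3, C5 carry oxygen (O1, O3, O5). This alternation marks the ring as a dearomatised phloroglucinol. A Danheiser benzannulation joins a siloxyalkyne (C2≡C3–O3) to a 3-alkoxy-2-methylcyclobutenone (C4, C5, C6, C1), forming C1–C2 and C3–C4 in one strain-driven pericyclic cascade and giving a phenol with three differentiated oxygens. The cyclobutenone delivers an (S)-but-3-en-2-yl ether on O5; after C6 acylation, a dearomative Claisen rearrangement relays its chirality to C4, and cross-metathesis converts butenyl into prenyl.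

Key step: step 10

Remark: the dearomatised compounds are enolised β-triketones; one tautomer is drawn (ketone at C5, enols at C1 and C3), and the (R) descriptor at C4 refers to it.
Remark: (S)-limonene 1,2-oxide, (R)-but-3-en-2-ol, (R)-2-methylbutanoic acid, 1-ethoxyprop-1-yne and LiC≡CSiMe3 solution are taken as commercial.
Remark: "silylated arm" below means [(1R,2S,5S)-2-methyl-5-(prop-1-en-2-yl)-2-(triethylsilyloxy)cyclopentyl]methyl; full names are in the compound list.

Step 1
Reactants: 1 (S)-limonene 1,2-oxide [(4S)-1-methyl-4-(prop-1-en-2-yl)-7-oxabicyclo[4.1.0]heptane, cis/trans mixture]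
Product: 3 (3S)-6-oxo-3-(prop-1-en-2-yl)heptanal, via limonene diol 2 (not isolated)
Conditions: H5IO6, THF/H2O, 0 °C to rt
Reagents that add atoms: water, O
Why: Acid-promoted epoxide hydrolysis followed in the same flask by Malaprade glycol cleavage should open the ring between the two oxygenated carbons without touching the 1,1-disubstituted alkene or the existing stereocentre.

Step 2
Reactants: 3 (3S)-6-oxo-3-(prop-1-en-2-yl)heptanal
Product: 4 (3S)-6-oxo-3-(prop-1-en-2-yl)heptanoic acid
Conditions: NaClO2, NaH2PO4, 2-methylbut-2-ene, t-BuOH/H2O, 0 °C to rt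
Reagents that add atoms: sodium chlorite, [Na+].[O-]Cl=O
Why: Pinnick oxidation is selective for the aldehyde, and the alkene scavenger consumes hypochlorous acid before it can attack the isopropenyl group.

Step 3
Reactants: 4 (3S)-6-oxo-3-(prop-1-en-2-yl)heptanoic acid
Product: 5 (1R,2S,5S)-5-methyl-2-(prop-1-en-2-yl)-6-oxabicyclo[3.2.0]heptan-7-one
Conditions: 2-bromo-1-propylpyridinium triflate, 4-pyrrolidinopyridine, i-Pr2NEt, CH2Cl2, rt
Reagents that add atoms: none
Why: In this nucleophile-catalysed aldol-lactonisation (NCAL) the catalyst-bound enolate of the activated acid adds to the methyl ketone and the alkoxide closes the β-lactone, which can only be cis-fused (new C–O and C–C(=O) bonds cis), while the resident isopropenyl group should take the exo position trans to the lactone carbonyl, so both new stereocentres follow from the (S) centre.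

Step 4
Reactants: 5 (1R,2S,5S)-5-methyl-2-(prop-1-en-2-yl)-6-oxabicyclo[3.2.0]heptan-7-one
Product: 6 (1S,2S,3S)-2-(hydroxymethyl)-1-methyl-3-(prop-1-en-2-yl)cyclopentan-1-ol
Conditions: LiAlH4, THF, 0 °C
Reagents that add atoms: none
Why: Hydride reduction of the strained β-lactone at its acyl carbon should give the 1,3-diol with all three stereocentres retained, since no bond to a stereocentre is broken.

Step 5
Reactants: 6 (1S,2S,3S)-2-(hydroxymethyl)-1-methyl-3-(prop-1-en-2-yl)cyclopentan-1-ol
Product: 8 [(1S,2S,5S)-2-methyl-5-(prop-1-en-2-yl)-2-(triethylsilyloxy)cyclopentyl]methyl trifluoromethanesulfonate, via hydroxy triflate 7 (not isolated)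
Conditions: Tf2O, 2,6-lutidine, CH2Cl2, −78 °C; then Et3SiOTf, −78 to −30 °C; cold work-up, used at once
Reagents that add atoms: trifluoromethanesulfonic anhydride, O=S(=O)(OS(=O)(=O)C(F)(F)F)C(F)(F)F; triethylsilyl trifluoromethanesulfonate, CC[Si](CC)(CC)OS(=O)(=O)C(F)(F)F
Why: The primary hydroxyl should be sulfonylated far faster than the tertiary one at −78 °C, and silylation of the tertiary alcohol in the same flask removes the internal nucleophile before oxetane formation can set in.

Step 6
Reactants: 8 [(1S,2S,5S)-2-methyl-5-(prop-1-en-2-yl)-2-(triethylsilyloxy)cyclopentyl]methyl trifluoromethanesulfonate; 9 lithium (trimethylsilyl)acetylide (LiC≡CSiMe3)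
Product: 11 triethyl{[(1S,2R,3S)-1-methyl-3-(prop-1-en-2-yl)-2-(prop-2-yn-1-yl)cyclopentyl]oxy}silane, via silylalkyne 10 (not isolated)
Conditions: THF/DMPU, −78 to 0 °C; then K2CO3, MeOH, rt
Reagents that add atoms: none
Why: SN2 alkylation of the acetylide by the primary triflate builds the propargyl arm with no stereocentre involved, and mild methanolysis then removes the alkynyl silane while the tertiary silyl ether survives.

Step 7
Reactants: 11 triethyl{[(1S,2R,3S)-1-methyl-3-(prop-1-en-2-yl)-2-(prop-2-yn-1-yl)cyclopentyl]oxy}silane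
Product: 13 triethyl{[(1S,2R,3S)-1-methyl-3-(prop-1-en-2-yl)-2-{3-[tri(propan-2-yl)silyloxy]prop-2-yn-1-yl}cyclopentyl]oxy}silane, via lithium ynolate 12 (not isolated)
Conditions: LiN(SiMe3)2, t-BuOOH, THF, −78 to 0 °C; then i-Pr3SiOTf, −78 to 0 °C
Reagents that add atoms: tert-butyl hydroperoxide, CC(C)(C)OO; triisopropylsilyl trifluoromethanesulfonate, CC(C)[Si](C(C)C)(C(C)C)OS(=O)(=O)C(F)(F)F
Why: The lithium acetylide should be oxidised by lithium tert-butyl peroxide to the lithium ynolate (oxygen transfer with loss of tert-butoxide), which the bulky silyl triflate traps on oxygen to give the siloxyalkyne.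

Step 8
Reactants: 14 1-ethoxyprop-1-yne; 15 acetyl chloride
Product: 18 3-hydroxy-2-methylcyclobut-2-en-1-one, via ketene 16 (not isolated), via ethoxycyclobutenone 17 (not isolated)
Conditions: Et3N, MeCN, 0 °C to rt; then 1 M HCl (aq), THF, rt
Reagents that add atoms: water, O
Why: Triethylamine dehydrochlorinates acetyl chloride to ketene, which should add to the electron-rich ynol ether in a regioselective [2+2] cycloaddition (alkyne carbon remote from oxygen to the ketene carbonyl carbon), and dilute acid then hydrolyses the vinylogous ester to the stable enol of 2-methylcyclobutane-1,3-dione.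

Step 9
Reactants: 18 3-hydroxy-2-methylcyclobut-2-en-1-one; 19 (2R)-but-3-en-2-ol
Product: 20 3-[(2S)-but-3-en-2-yloxy]-2-methylcyclobut-2-en-1-one
Conditions: PPh3, DIAD, THF, 0 °C to rt
Reagents that add atoms: none
Why: In this Mitsunobu etherification the strongly acidic enol (a vinylogous carboxylic acid) should be alkylated on oxygen with SN2 inversion, so the (R)-alcohol gives the (S)-ether, and the two enol oxygens of the symmetric dione are equivalent, so no regiochemical issue arises.

Step 10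
Reactants: 13 triethyl{[(1S,2R,3S)-1-methyl-3-(prop-1-en-2-yl)-2-{3-[tri(propan-2-yl)silyloxy]prop-2-yn-1-yl}cyclopentyl]oxy}silane; 20 3-[(2S)-but-3-en-2-yloxy]-2-methylcyclobut-2-en-1-one
Product: 25 5-[(2S)-but-3-en-2-yloxy]-4-methyl-2-(silylated arm)-3-[tri(propan-2-yl)silyloxy]phenol, via vinylketene 21 (not isolated), via vinylcyclobutenone 22 (not isolated), via dienylketene 23 (not isolated), via cyclohexadienone 24 (not isolated)
Conditions: toluene (degassed), 90 °C, sealed tube
Reagents that add atoms: none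
Why: Heating should open cyclobutenone 20 by 4π-electrocyclic cleavage of its C1–C6 bond to vinylketene 21, whose ketene C=C adds to siloxyalkyne 13 in a regioselective [2+2] cycloaddition that makes C1–C2 and C3–C4 at once (2-vinylcyclobutenone 22); a second 4π opening (C1–C4 bond) gives dienylketene 23, which closes the six-membered ring by thermal disrotatory 6π-electrocyclisation (C1–C6) to dienone 24 and tautomerises to phenol 25. This is the Danheiser benzannulation in its siloxyalkyne form, driven by release of strain from both four-membered rings and by the final aromatisation. The regioselectivity it needs is secured by polarisation: the nucleophilic alkyne carbon remote from oxygen (C2) attacks the ketene carbonyl carbon (C1), so the silyloxy carbon C3 ends next to the methyl-bearing C4, and O1, O3 and O5 emerge as free phenol, silyl ether and butenyl ether. No stereocentre is created; the (S)-butenyl ether and the three cyclopentane centres are spectators, and the allyl vinyl ether in 20 is a vinylogous ester that should resist Claisen rearrangement at this temperature. The tertiary alcohol is silylated so that it cannot trap the ketenes.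

Step 11
Reactants: 25 5-[(2S)-but-3-en-2-yloxy]-4-methyl-2-(silylated arm)-3-[tri(propan-2-yl)silyloxy]phenol; 26 (2R)-2-methylbutanoic acid
Product: 29 (2R)-1-{6-[(2S)-but-3-en-2-yloxy]-2-hydroxy-5-methyl-3-(silylated arm)-4-[tri(propan-2-yl)silyloxy]phenyl}-2-methylbutan-1-one, via acid chloride 27 (not isolated), via magnesium phenoxide 28 (not isolated)
Conditions: 26, (COCl)2, cat. DMF, CH2Cl2, 0 °C to rt, evaporate; 25, EtMgBr, toluene, 0 °C to rt; then add 27, rt to 50 °C
Reagents that add atoms: none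
Why: In this ortho-coordinated C-acylation of a magnesium phenoxide the metal binds the acid chloride and delivers it to C6, the only free ring carbon (ortho to O1, the other ortho carbon C2 being substituted), under base-free and non-acidic conditions that should leave the butenyl ether, both silyl ethers, the isopropenyl group and the α-stereocentre of the acyl unit intact.

Step 12
Reactants: 29 (2R)-1-{6-[(2S)-but-3-en-2-yloxy]-2-hydroxy-5-methyl-3-(silylated arm)-4-[tri(propan-2-yl)silyloxy]phenyl}-2-methylbutan-1-one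
Product: 30 (6R)-6-[(2E)-but-2-en-1-yl]-3-hydroxy-6-methyl-4-(silylated arm)-2-[(2R)-2-methylbutanoyl]-5-[tri(propan-2-yl)silyloxy]cyclohexa-2,4-dien-1-one
Conditions: toluene, 130 °C, sealed tube
Reagents that add atoms: none
Why: In this dearomatising aromatic Claisen rearrangement the butenyl group should shift from O5 to the methyl-bearing C4 rather than to the acyl-bearing C6 (which would give a congested, cross-conjugated 2,2-disubstituted trione), and a chair transition state with the carbinol methyl equatorial delivers the allyl terminus to one face of C4, so the (S) carbinol centre is relayed to the (R) quaternary centre with an E-butenyl chain, the free O1–H letting the dienone settle as the hydrogen-bonded enolised triketone.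

Step 13
Reactants: 30 (6R)-6-[(2E)-but-2-en-1-yl]-3-hydroxy-6-methyl-4-(silylated arm)-2-[(2R)-2-methylbutanoyl]-5-[tri(propan-2-yl)silyloxy]cyclohexa-2,4-dien-1-one
Product: 31 (6R)-3-hydroxy-6-methyl-4-(silylated arm)-2-[(2R)-2-methylbutanoyl]-6-(3-methylbut-2-en-1-yl)-5-[tri(propan-2-yl)silyloxy]cyclohexa-2,4-dien-1-one
Conditions: second-generation Grubbs catalyst (H2IMes)(PCy3)Cl2Ru=CHPh (5 mol %), 2-methylbut-2-ene (excess), CH2Cl2, 40 °C
Reagents that add atoms: 2-methylbut-2-ene, CC=C(C)C
Why: In this olefin cross-metathesis the 1,2-disubstituted butenyl alkene should exchange its ethylidene end for isopropylidene from excess 2-methylbut-2-ene, while the hindered 1,1-disubstituted isopropenyl group is expected to stay inert because it could only lead to a tetrasubstituted alkene.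

Step 14
Reactants: 31 (6R)-3-hydroxy-6-methyl-4-(silylated arm)-2-[(2R)-2-methylbutanoyl]-6-(3-methylbut-2-en-1-yl)-5-[tri(propan-2-yl)silyloxy]cyclohexa-2,4-dien-1-one
Product: 32 (6R)-3,5-dihydroxy-4-{[(1R,2S,5S)-2-hydroxy-2-methyl-5-(prop-1-en-2-yl)cyclopentyl]methyl}-6-methyl-2-[(2R)-2-methylbutanoyl]-6-(3-methylbut-2-en-1-yl)cyclohexa-2,4-dien-1-one (target)
Conditions: n-Bu4NF, THF, 0 °C to rt; pH 5 buffer work-up
Reagents that add atoms: none
Why: Fluoride should cleave the vinylogous silyl ester at O3 and the tertiary triethylsilyl ether without acid, so the tertiary alcohol cannot cyclise onto the C3 enol or eliminate, and the buffered work-up returns the enolised triketone with all five stereocentres untouched.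

Compound list
1 | (4S)-1-methyl-4-(prop-1-en-2-yl)-7-oxabicyclo[4.1.0]heptane [(S)-limonene 1,2-oxide, cis/trans mixture at the epoxide] | CC12OC1C[C@H](CC2)C(C)=C | starting material
2 | (4S)-1-methyl-4-(prop-1-en-2-yl)cyclohexane-1,2-diol (diastereomer mixture) | CC1(O)C(O)C[C@H](CC1)C(C)=C | intermediate
3 | (3S)-6-oxo-3-(prop-1-en-2-yl)heptanal | O=CC[C@H](CCC(C)=O)C(C)=C | intermediate
4 | (3S)-6-oxo-3-(prop-1-en-2-yl)heptanoic acid | OC(=O)C[C@H](CCC(C)=O)C(C)=C | intermediate
5 | (1R,2S,5S)-5-methyl-2-(prop-1-en-2-yl)-6-oxabicyclo[3.2.0]heptan-7-one (cis-fused β-lactone, isopropenyl trans to the lactone carbonyl) | C=C(C)[C@H]1CC[C@]2(C)OC(=O)[C@H]12 | intermediate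
6 | (1S,2S,3S)-2-(hydroxymethyl)-1-methyl-3-(prop-1-en-2-yl)cyclopentan-1-ol | C=C(C)[C@H]1CC[C@](C)(O)[C@@H]1CO | intermediate
7 | [(1S,2S,5S)-2-hydroxy-2-methyl-5-(prop-1-en-2-yl)cyclopentyl]methyl trifluoromethanesulfonate | C=C(C)[C@H]1CC[C@](C)(O)[C@@H]1COS(=O)(=O)C(F)(F)F | intermediate
8 | [(1S,2S,5S)-2-methyl-5-(prop-1-en-2-yl)-2-(triethylsilyloxy)cyclopentyl]methyl trifluoromethanesulfonate | C=C(C)[C@H]1CC[C@](C)(O[Si](CC)(CC)CC)[C@@H]1COS(=O)(=O)C(F)(F)F | intermediate
9 | lithium (trimethylsilyl)acetylide | [Li]C#C[Si](C)(C)C | starting material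
10 | triethyl{[(1S,2R,3S)-1-methyl-3-(prop-1-en-2-yl)-2-[3-(trimethylsilyl)prop-2-yn-1-yl]cyclopentyl]oxy}silane | C=C(C)[C@H]1CC[C@](C)(O[Si](CC)(CC)CC)[C@@H]1CC#C[Si](C)(C)C | intermediate
11 | triethyl{[(1S,2R,3S)-1-methyl-3-(prop-1-en-2-yl)-2-(prop-2-yn-1-yl)cyclopentyl]oxy}silane | C=C(C)[C@H]1CC[C@](C)(O[Si](CC)(CC)CC)[C@@H]1CC#C | intermediate
12 | lithium 3-[(1R,2S,5S)-2-methyl-5-(prop-1-en-2-yl)-2-(triethylsilyloxy)cyclopentyl]prop-1-yn-1-olate | C=C(C)[C@H]1CC[C@](C)(O[Si](CC)(CC)CC)[C@@H]1CC#CO[Li] | intermediate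
13 | triethyl{[(1S,2R,3S)-1-methyl-3-(prop-1-en-2-yl)-2-{3-[tri(propan-2-yl)silyloxy]prop-2-yn-1-yl}cyclopentyl]oxy}silane | C=C(C)[C@H]1CC[C@](C)(O[Si](CC)(CC)CC)[C@@H]1CC#CO[Si](C(C)C)(C(C)C)C(C)C | intermediate
14 | 1-ethoxyprop-1-yne | CC#COCC | starting material
15 | acetyl chloride | CC(=O)Cl | starting material
16 | ketene (ethenone) | C=C=O | intermediate
17 | 3-ethoxy-2-methylcyclobut-2-en-1-one | CCOC1=C(C)C(=O)C1 | intermediate
18 | 3-hydroxy-2-methylcyclobut-2-en-1-one (enol of 2-methylcyclobutane-1,3-dione) | CC1=C(O)CC1=O | intermediate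
19 | (2R)-but-3-en-2-ol | C[C@@H](O)C=C | starting material
20 | 3-[(2S)-but-3-en-2-yloxy]-2-methylcyclobut-2-en-1-one | C[C@H](OC1=C(C)C(=O)C1)C=C | intermediate
21 | 3-[(2S)-but-3-en-2-yloxy]-2-methylbuta-1,3-dien-1-one | C=C(O[C@@H](C)C=C)C(C)=C=O | intermediate
22 | 4-{1-[(2S)-but-3-en-2-yloxy]ethenyl}-4-methyl-2-{[(1R,2S,5S)-2-methyl-5-(prop-1-en-2-yl)-2-(triethylsilyloxy)cyclopentyl]methyl}-3-[tri(propan-2-yl)silyloxy]cyclobut-2-en-1-one (both configurations at the ring sp3 carbon) | C=C(C)[C@H]1CC[C@](C)(O[Si](CC)(CC)CC)[C@@H]1CC1=C(O[Si](C(C)C)(C(C)C)C(C)C)C(C)(C(=C)O[C@@H](C)C=C)C1=O | intermediate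
23 | (3E)-5-[(2S)-but-3-en-2-yloxy]-4-methyl-2-{[(1R,2S,5S)-2-methyl-5-(prop-1-en-2-yl)-2-(triethylsilyloxy)cyclopentyl]methyl}-3-[tri(propan-2-yl)silyloxy]hexa-1,3,5-trien-1-one (ketene-bearing carbon and alkoxyvinyl group cis) | C=C(C)[C@H]1CC[C@](C)(O[Si](CC)(CC)CC)[C@@H]1CC(=C=O)/C(O[Si](C(C)C)(C(C)C)C(C)C)=C(C)\C(=C)O[C@@H](C)C=C | intermediate
24 | 5-[(2S)-but-3-en-2-yloxy]-4-methyl-2-{[(1R,2S,5S)-2-methyl-5-(prop-1-en-2-yl)-2-(triethylsilyloxy)cyclopentyl]methyl}-3-[tri(propan-2-yl)silyloxy]cyclohexa-2,4-dien-1-one | C=C(C)[C@H]1CC[C@](C)(O[Si](CC)(CC)CC)[C@@H]1CC1=C(O[Si](C(C)C)(C(C)C)C(C)C)C(C)=C(O[C@@H](C)C=C)CC1=O | intermediate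
25 | 5-[(2S)-but-3-en-2-yloxy]-4-methyl-2-{[(1R,2S,5S)-2-methyl-5-(prop-1-en-2-yl)-2-(triethylsilyloxy)cyclopentyl]methyl}-3-[tri(propan-2-yl)silyloxy]phenol | C=C(C)[C@H]1CC[C@](C)(O[Si](CC)(CC)CC)[C@@H]1Cc1c(O)cc(O[C@@H](C)C=C)c(C)c1O[Si](C(C)C)(C(C)C)C(C)C | intermediate
26 | (2R)-2-methylbutanoic acid | CC[C@@H](C)C(=O)O | starting material
27 | (2R)-2-methylbutanoyl chloride | CC[C@@H](C)C(=O)Cl | intermediate
28 | bromomagnesium phenoxide of 25 | C=C(C)[C@H]1CC[C@](C)(O[Si](CC)(CC)CC)[C@@H]1Cc1c(O[Mg]Br)cc(O[C@@H](C)C=C)c(C)c1O[Si](C(C)C)(C(C)C)C(C)C | intermediate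
29 | (2R)-1-{6-[(2S)-but-3-en-2-yloxy]-2-hydroxy-5-methyl-3-{[(1R,2S,5S)-2-methyl-5-(prop-1-en-2-yl)-2-(triethylsilyloxy)cyclopentyl]methyl}-4-[tri(propan-2-yl)silyloxy]phenyl}-2-methylbutan-1-one | C=C(C)[C@H]1CC[C@](C)(O[Si](CC)(CC)CC)[C@@H]1Cc1c(O)c(C(=O)[C@H](C)CC)c(O[C@@H](C)C=C)c(C)c1O[Si](C(C)C)(C(C)C)C(C)C | intermediate
30 | (6R)-6-[(2E)-but-2-en-1-yl]-3-hydroxy-6-methyl-4-{[(1R,2S,5S)-2-methyl-5-(prop-1-en-2-yl)-2-(triethylsilyloxy)cyclopentyl]methyl}-2-[(2R)-2-methylbutanoyl]-5-[tri(propan-2-yl)silyloxy]cyclohexa-2,4-dien-1-one | C=C(C)[C@H]1CC[C@](C)(O[Si](CC)(CC)CC)[C@@H]1CC1=C(O[Si](C(C)C)(C(C)C)C(C)C)[C@@](C)(C/C=C/C)C(=O)C(C(=O)[C@H](C)CC)=C1O | intermediate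
31 | (6R)-3-hydroxy-6-methyl-4-{[(1R,2S,5S)-2-methyl-5-(prop-1-en-2-yl)-2-(triethylsilyloxy)cyclopentyl]methyl}-2-[(2R)-2-methylbutanoyl]-6-(3-methylbut-2-en-1-yl)-5-[tri(propan-2-yl)silyloxy]cyclohexa-2,4-dien-1-one | C=C(C)[C@H]1CC[C@](C)(O[Si](CC)(CC)CC)[C@@H]1CC1=C(O[Si](C(C)C)(C(C)C)C(C)C)[C@@](C)(CC=C(C)C)C(=O)C(C(=O)[C@H](C)CC)=C1O | intermediate
32 | (6R)-3,5-dihydroxy-4-{[(1R,2S,5S)-2-hydroxy-2-methyl-5-(prop-1-en-2-yl)cyclopentyl]methyl}-6-methyl-2-[(2R)-2-methylbutanoyl]-6-(3-methylbut-2-en-1-yl)cyclohexa-2,4-dien-1-one | C=C(C)[C@H]1CC[C@](C)(O)[C@@H]1CC1=C(O)[C@@](C)(CC=C(C)C)C(=O)C(C(=O)[C@H](C)CC)=C1O | target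

Total step count: 14. Longest linear sequence: 12 (steps 1–7, then 10–14).

Steps most likely to fail

Step 10. The electrocyclic opening of the donor-stabilised cyclobutenone 20 may need temperatures at which [3,3] shifts of the butenyl ether compete, either within 20 (onto the methyl-bearing carbon) or in 25 (onto the still unsubstituted C6). The fallback sets out from 19 and 13 and returns at 25; it generates vinylketene 21 at 0 °C by 1,4-dehydrochlorination of an unsaturated acid chloride instead of by ring opening. Mitsunobu O-alkylation of commercial ethyl 2-methyl-3-oxobutanoate with 19 (PPh3, DIAD) would give ethyl (2E)-3-[(2S)-but-3-en-2-yloxy]-2-methylbut-2-enoate F1 (alkene geometry immaterial). LiOH hydrolysis would give (2E)-3-[(2S)-but-3-en-2-yloxy]-2-methylbut-2-enoic acid F2, and 1-chloro-N,N,2-trimethylprop-1-en-1-amine would give (2E)-3-[(2S)-but-3-en-2-yloxy]-2-methylbut-2-enoyl chloride F3. Slow addition of Et3N to F3 and 13 in CH2Cl2 at 0 °C would release 21, which 13 traps as 22; warming to about 60 °C would then carry 22 through 23 and 24 to 25.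

Step 12. The butenyl group may migrate in part to the acyl-bearing C6, or chirality transfer may erode through a boat transition state. The fallback sets out from 29 and returns at 30; it replaces the thermal sigmatropic shift by ionisation and recombination. Pd2(dba)3 (zerovalent palladium) with a chiral bisphosphine (the DACH-phenyl ligand, both enantiomers screened for the matched case) in toluene at rt would ionise the butenyl ether to a π-butenyl palladium phenoxide ion pair. This recombines at C4 through the unsubstituted allyl terminus (asymmetric allylic dearomatisation), with the ligand rather than the carbinol centre selecting the face. No compound outside the list is formed.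

Step 11. O-acylation of the phenoxide may outrun C-acylation at the crowded C6. The fallback sets out from 25 and 26 and returns at 29; it uses halogen–metal exchange instead of phenoxide acylation. N-Bromosuccinimide (CH2Cl2, −78 °C) would brominate the only free ring position to give 2-bromo-3-[(2S)-but-3-en-2-yloxy]-4-methyl-6-{[(1R,2S,5S)-2-methyl-5-(prop-1-en-2-yl)-2-(triethylsilyloxy)cyclopentyl]methyl}-5-[tri(propan-2-yl)silyloxy]phenol F4. Acid 26 would be converted (MeNHOMe·HCl, EDC·HCl, i-Pr2NEt) into (2R)-N-methoxy-N,2-dimethylbutanamide F5. Deprotonation of F4 (MeLi, one equivalent), bromine–lithium exchange (t-BuLi, THF, −78 °C) and addition of F5 would give 29 after work-up.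

Further compounds
F1 | step 10 | ethyl (2E)-3-[(2S)-but-3-en-2-yloxy]-2-methylbut-2-enoate | CCOC(=O)/C(C)=C(C)/O[C@@H](C)C=C
F2 | step 10 | (2E)-3-[(2S)-but-3-en-2-yloxy]-2-methylbut-2-enoic acid | OC(=O)/C(C)=C(C)/O[C@@H](C)C=C
F3 | step 10 | (2E)-3-[(2S)-but-3-en-2-yloxy]-2-methylbut-2-enoyl chloride | ClC(=O)/C(C)=C(C)/O[C@@H](C)C=C
F0 | step 12 | none | none
F4 | step 11 | 2-bromo-3-[(2S)-but-3-en-2-yloxy]-4-methyl-6-{[(1R,2S,5S)-2-methyl-5-(prop-1-en-2-yl)-2-(triethylsilyloxy)cyclopentyl]methyl}-5-[tri(propan-2-yl)silyloxy]phenol | C=C(C)[C@H]1CC[C@](C)(O[Si](CC)(CC)CC)[C@@H]1Cc1c(O)c(Br)c(O[C@@H](C)C=C)c(C)c1O[Si](C(C)C)(C(C)C)C(C)C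
F5 | step 11 | (2R)-N-methoxy-N,2-dimethylbutanamide | CC[C@@H](C)C(=O)N(C)OC
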